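**Assumption:** the SMILES is read as lactone (3S,4S), arm on the C‑4 benzyl ring (1S,2S), arm on the C‑3 benzyl ring (1S,2R); methyl dihydroferulate and both enantiomers of 4‑benzyl‑2‑oxazolidinone are taken as catalogue chemicals.

## Retrosynthetic overview

1. The two arms differ in relative configuration (anti on the C‑4 benzyl ring, syn on the C‑3 benzyl ring), so the two halves are built separately. All eight OH groups are carried as TBS ethers and freed in one final step.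
2. The lactone is the only ring formed and is made last. The C8–C8′ bond comes from a one‑electron oxidative coupling of two dihydroferulate‑type enolates (chiral imide enolate of the anti half, ester enolate of the syn half), echoing the 8–8′ coupling of lignan biogenesis. C9′–O then closes onto C9; the auxiliary sets C‑4 and base equilibration to trans sets C‑3.
3. Both arms come from one (S)‑oxazolidinone arylacetyl imide and TBS‑vanillin: a Bu2BOTf syn‑aldol gives the (1S,2R) arm and a MgCl2/TMSCl anti‑aldol gives the (1S,2S) arm; each is followed by reductive auxiliary removal.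
4. The arylacetic acid comes from methyl dihydroferulate by O‑allylation, Claisen rearrangement and ozonolysis/oxidation.

**Abbreviations:** TBS = tert‑butyldimethylsilyl. G = 4‑(TBSO)‑3‑methoxyphenyl. Q = 2‑(TBSO)‑3‑methoxy‑5‑(3‑methoxy‑3‑oxopropyl)phenyl (core ring with its methyl propanoate chain). Ar‑syn = 4‑(TBSO)‑3‑methoxy‑5‑[(1S,2R)‑1,3‑bis(TBSO)‑1‑G‑propan‑2‑yl]phenyl. Ar‑anti = the (1S,2S) diastereomer of Ar‑syn. In arm descriptors C‑1 is the carbinol carbon bearing G and C‑2 the carbon bearing the core ring.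

## Route

Step 1
Reactants: 1 methyl 3-(4-hydroxy-3-methoxyphenyl)propanoate; 2 allyl bromide
Product: 3 methyl 3-[4-(allyloxy)-3-methoxyphenyl]propanoate
Conditions: K2CO3, acetone, reflux
Reagents that add atoms: none
Why: Williamson etherification; the phenoxide is the only nucleophile formed under carbonate conditions.

Step 2
Reactants: 3 methyl 3-[4-(allyloxy)-3-methoxyphenyl]propanoate
Product: 4 methyl 3-(3-allyl-4-hydroxy-5-methoxyphenyl)propanoate
Conditions: N,N-diethylaniline, 200 °C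
Reagents that add atoms: none
Why: Aromatic Claisen rearrangement ([3,3]); only the free ortho position (C‑5) can re‑aromatise, so the allyl group ends up there.

Step 3
Reactants: 4 methyl 3-(3-allyl-4-hydroxy-5-methoxyphenyl)propanoate
Product: 5 methyl 3-[3-allyl-4-(TBSO)-5-methoxyphenyl]propanoate
Conditions: TBSCl, imidazole, DMF, rt
Reagents that add atoms: tert-butyldimethylsilyl chloride, CC(C)(C)[Si](C)(C)Cl
Why: Imidazole‑promoted silylation masks the phenol so the later arylacetic acid cannot lactonise and the phenol survives enolate chemistry.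

Step 4
Reactants: 5 methyl 3-[3-allyl-4-(TBSO)-5-methoxyphenyl]propanoate
Product: 7 2-[2-(TBSO)-3-methoxy-5-(3-methoxy-3-oxopropyl)phenyl]acetic acid (Q-acetic acid), via arylacetaldehyde 6 (not isolated)
Conditions: O3, CH2Cl2/MeOH, −78 °C (Sudan III end point); Me2S; then NaClO2, NaH2PO4, 2-methyl-2-butene, t-BuOH/H2O, rt
Reagents that add atoms: ozone, [O-][O+]=O; sodium chlorite, [Na+].[O-]Cl=O
Why: Ozonolysis of the terminal alkene (faster than attack on the arene when ozone is titrated) followed by Pinnick oxidation of the crude aldehyde.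

Step 5
Reactants: 7 Q-acetic acid; 8 (S)-4-benzyl-1,3-oxazolidin-2-one
Product: 10 (4S)-4-benzyl-3-(Q-acetyl)-1,3-oxazolidin-2-one, via mixed pivalic anhydride 9 (not isolated)
Conditions: PivCl, Et3N, THF, −20 °C; then 8, LiCl, −20 °C → rt
Reagents that add atoms: pivaloyl chloride, CC(C)(C)C(=O)Cl (its acyl group is carried only by intermediate 9)
Why: N‑acylation of the oxazolidinone through a mixed anhydride under LiCl/Et3N, mild enough to avoid ketene formation from the arylacetyl unit.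

Step 6
Reactants: 11 vanillin
Product: 12 4-(TBSO)-3-methoxybenzaldehyde
Conditions: TBSCl, imidazole, DMF, rt
Reagents that add atoms: tert-butyldimethylsilyl chloride, CC(C)(C)[Si](C)(C)Cl
Why: Standard phenol silylation so the aldehyde tolerates boron and magnesium enolates.

Step 7
Reactants: 10 (4S)-4-benzyl-3-(Q-acetyl)-1,3-oxazolidin-2-one; 12 4-(TBSO)-3-methoxybenzaldehyde
Product: 13 (4S)-4-benzyl-3-[(2S,3S)-3-hydroxy-2-Q-3-G-propanoyl]-1,3-oxazolidin-2-one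
Conditions: Bu2BOTf, i-Pr2NEt, CH2Cl2, −78 → 0 °C; 12, −78 → 0 °C; pH 7 buffer, MeOH, H2O2
Reagents that add atoms: none
Why: Evans syn‑aldol; the Z‑boron enolate reacts through a Zimmerman–Traxler chair with the dipole‑minimised auxiliary, setting both arm centres as the (2S,3S) syn adduct.

Step 8
Reactants: 13 (4S)-4-benzyl-3-[(2S,3S)-3-hydroxy-2-Q-3-G-propanoyl]-1,3-oxazolidin-2-one
Product: 14 (1S,2R)-1-G-2-Q-propane-1,3-diol
Conditions: LiBH4 (1.2 equiv), H2O (1.2 equiv), Et2O, 0 °C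
Reagents that add atoms: none
Why: Reductive cleavage of the N‑acyloxazolidinone; the activated imide carbonyl is reduced much faster than the unactivated methyl ester at 0 °C, and no stereocentre is touched (the C‑2 descriptor changes only by CIP priority).

Step 9
Reactants: 14 (1S,2R)-1-G-2-Q-propane-1,3-diol
Product: 15 methyl 3-(Ar-syn)propanoate
Conditions: TBSOTf, 2,6-lutidine, CH2Cl2, 0 °C
Reagents that add atoms: tert-butyldimethylsilyl triflate, CC(C)(C)[Si](C)(C)OS(=O)(=O)C(F)(F)F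
Why: Silyl triflate protection of both the primary and the hindered benzylic hydroxyl, giving ethers stable to LDA.

Step 10
Reactants: 10 (4S)-4-benzyl-3-(Q-acetyl)-1,3-oxazolidin-2-one; 12 4-(TBSO)-3-methoxybenzaldehyde
Product: 17 (4S)-4-benzyl-3-[(2R,3S)-3-hydroxy-2-Q-3-G-propanoyl]-1,3-oxazolidin-2-one, via TMS-ether aldol adduct 16 (not isolated)
Conditions: MgCl2 (20 mol %), Et3N, TMSCl, EtOAc, rt; then THF/1 N HCl
Reagents that add atoms: chlorotrimethylsilane, C[Si](C)(C)Cl (its silyl group is carried only by intermediate 16)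
Why: Magnesium halide‑catalysed anti‑aldol of an N‑acyloxazolidinone; the chelated Z‑enolate is expected to react through a boat transition state on the face opposite the benzyl group (opposite to the boron case), giving the (2R,3S) anti adduct from the same imide.

Step 11
Reactants: 17 (4S)-4-benzyl-3-[(2R,3S)-3-hydroxy-2-Q-3-G-propanoyl]-1,3-oxazolidin-2-one
Product: 18 (1S,2S)-1-G-2-Q-propane-1,3-diol
Conditions: LiBH4 (1.2 equiv), H2O (1.2 equiv), Et2O, 0 °C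
Reagents that add atoms: none
Why: Reductive cleavage of the N‑acyloxazolidinone, chemoselective over the methyl ester as in step 8.

Step 12
Reactants: 18 (1S,2S)-1-G-2-Q-propane-1,3-diol
Product: 19 methyl 3-(Ar-anti)propanoate
Conditions: TBSOTf, 2,6-lutidine, CH2Cl2, 0 °C
Reagents that add atoms: tert-butyldimethylsilyl triflate, CC(C)(C)[Si](C)(C)OS(=O)(=O)C(F)(F)F
Why: Bis‑silylation as in step 9.

Step 13
Reactants: 19 methyl 3-(Ar-anti)propanoate
Product: 20 3-(Ar-anti)propanoic acid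
Conditions: Me3SnOH, 1,2-dichloroethane, 80 °C; 5 % HCl wash
Reagents that add atoms: trimethyltin hydroxide, C[Sn](C)(C)O
Why: Organotin hydroxide ester hydrolysis is near neutral and should spare the aryl and alkyl silyl ethers that LiOH would cleave.

Step 14
Reactants: 20 3-(Ar-anti)propanoic acid; 21 (R)-4-benzyl-1,3-oxazolidin-2-one
Product: 23 (4R)-4-benzyl-3-[3-(Ar-anti)propanoyl]-1,3-oxazolidin-2-one, via mixed pivalic anhydride 22 (not isolated)
Conditions: PivCl, Et3N, THF, −20 °C; then 21, LiCl, −20 °C → rt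
Reagents that add atoms: pivaloyl chloride, CC(C)(C)C(=O)Cl (its acyl group is carried only by intermediate 22)
Why: Mixed‑anhydride N‑acylation as in step 5.

Step 15
Reactants: 23 (4R)-4-benzyl-3-[3-(Ar-anti)propanoyl]-1,3-oxazolidin-2-one; 15 methyl 3-(Ar-syn)propanoate (1.3 equiv)
Product: 24 methyl (3S)-4-[(4R)-4-benzyl-2-oxo-1,3-oxazolidin-3-yl]-2-(Ar-syn-methyl)-3-(Ar-anti-methyl)-4-oxobutanoate (C‑2 epimer mixture)
Conditions: LDA (2.3 equiv), THF, −78 °C; then Fe(acac)3 (2.2 equiv), −78 °C → rt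
Reagents that add atoms: none
Why: Intermolecular oxidative enolate heterocoupling (Fe(III) one‑electron oxidation of an imide/ester enolate pair) forms C8–C8′; bond formation on the face of the chelated Z‑imide enolate opposite the (R)‑benzyl group (Evans alkylation sense) sets C‑3 as S, while the ester α‑carbon forms as a mixture that is corrected in step 16.

Step 16
Reactants: 24 methyl (3S)-4-[(4R)-4-benzyl-2-oxo-1,3-oxazolidin-3-yl]-2-(Ar-syn-methyl)-3-(Ar-anti-methyl)-4-oxobutanoate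
Product: 26 (3S,4S)-3-(Ar-syn-methyl)-4-(Ar-anti-methyl)dihydrofuran-2(3H)-one, via hydroxy ester 25 (not isolated)
Conditions: LiBH4 (1.1 equiv), MeOH (1.1 equiv), THF, 0 °C; then DBU, toluene, 60 °C
Reagents that add atoms: none
Why: Chemoselective imide reduction gives a γ‑hydroxy ester that lactonises, and DBU equilibrates the enolisable C‑3 to the thermodynamically favoured trans‑3,4‑dibenzyl lactone (3S), C‑4 being fixed.

Step 17
Reactants: 26 (3S,4S)-3-(Ar-syn-methyl)-4-(Ar-anti-methyl)dihydrofuran-2(3H)-one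
Product: 27 (3S,4S)-3-{4-hydroxy-3-[(1S,2R)-1,3-dihydroxy-1-(4-hydroxy-3-methoxyphenyl)propan-2-yl]-5-methoxybenzyl}-4-{4-hydroxy-3-[(1S,2S)-1,3-dihydroxy-1-(4-hydroxy-3-methoxyphenyl)propan-2-yl]-5-methoxybenzyl}dihydrofuran-2(3H)-one
Conditions: TBAF (12 equiv), AcOH (12 equiv), THF, 0 °C → rt
Reagents that add atoms: none
Why: Fluoride desilylation of all eight silyl ethers; the acetic acid buffer avoids lactone opening and quinone‑methide chemistry, and no acid strong enough to close the phenylcoumaran is present.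

## Compound list

1 | methyl 3-(4-hydroxy-3-methoxyphenyl)propanoate | COC(=O)CCc1ccc(O)c(OC)c1 | starting material
2 | allyl bromide | C=CCBr | starting material
3 | methyl 3-[4-(allyloxy)-3-methoxyphenyl]propanoate | COC(=O)CCc1ccc(OCC=C)c(OC)c1 | intermediate
4 | methyl 3-(3-allyl-4-hydroxy-5-methoxyphenyl)propanoate | COC(=O)CCc1cc(CC=C)c(O)c(OC)c1 | intermediate
5 | methyl 3-[3-allyl-4-(TBSO)-5-methoxyphenyl]propanoate | COC(=O)CCc1cc(CC=C)c(O[Si](C)(C)C(C)(C)C)c(OC)c1 | intermediate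
6 | methyl 3-[4-(TBSO)-3-methoxy-5-(2-oxoethyl)phenyl]propanoate | COC(=O)CCc1cc(CC=O)c(O[Si](C)(C)C(C)(C)C)c(OC)c1 | intermediate
7 | 2-[2-(TBSO)-3-methoxy-5-(3-methoxy-3-oxopropyl)phenyl]acetic acid | COC(=O)CCc1cc(CC(=O)O)c(O[Si](C)(C)C(C)(C)C)c(OC)c1 | intermediate
8 | (S)-4-benzyl-1,3-oxazolidin-2-one | O=C1N[C@@H](Cc2ccccc2)CO1 | starting material
9 | Q-acetic pivalic anhydride | COC(=O)CCc1cc(CC(=O)OC(=O)C(C)(C)C)c(O[Si](C)(C)C(C)(C)C)c(OC)c1 | intermediate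
10 | (4S)-4-benzyl-3-(Q-acetyl)-1,3-oxazolidin-2-one | COC(=O)CCc1cc(CC(=O)N2[C@@H](Cc3ccccc3)COC2=O)c(O[Si](C)(C)C(C)(C)C)c(OC)c1 | intermediate
11 | vanillin | COc1cc(C=O)ccc1O | starting material
12 | 4-(TBSO)-3-methoxybenzaldehyde | COc1cc(C=O)ccc1O[Si](C)(C)C(C)(C)C | intermediate
13 | (4S)-4-benzyl-3-[(2S,3S)-3-hydroxy-2-Q-3-G-propanoyl]-1,3-oxazolidin-2-one | COC(=O)CCc1cc([C@H](C(=O)N2[C@@H](Cc3ccccc3)COC2=O)[C@H](O)c4ccc(O[Si](C)(C)C(C)(C)C)c(OC)c4)c(O[Si](C)(C)C(C)(C)C)c(OC)c1 | intermediate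
14 | (1S,2R)-1-G-2-Q-propane-1,3-diol | COC(=O)CCc1cc([C@H](CO)[C@H](O)c2ccc(O[Si](C)(C)C(C)(C)C)c(OC)c2)c(O[Si](C)(C)C(C)(C)C)c(OC)c1 | intermediate
15 | methyl 3-(Ar-syn)propanoate | COC(=O)CCc1cc([C@H](CO[Si](C)(C)C(C)(C)C)[C@H](O[Si](C)(C)C(C)(C)C)c2ccc(O[Si](C)(C)C(C)(C)C)c(OC)c2)c(O[Si](C)(C)C(C)(C)C)c(OC)c1 | intermediate
16 | (4S)-4-benzyl-3-[(2R,3S)-2-Q-3-G-3-(trimethylsilyloxy)propanoyl]-1,3-oxazolidin-2-one | COC(=O)CCc1cc([C@@H](C(=O)N2[C@@H](Cc3ccccc3)COC2=O)[C@H](O[Si](C)(C)C)c4ccc(O[Si](C)(C)C(C)(C)C)c(OC)c4)c(O[Si](C)(C)C(C)(C)C)c(OC)c1 | intermediate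
17 | (4S)-4-benzyl-3-[(2R,3S)-3-hydroxy-2-Q-3-G-propanoyl]-1,3-oxazolidin-2-one | COC(=O)CCc1cc([C@@H](C(=O)N2[C@@H](Cc3ccccc3)COC2=O)[C@H](O)c4ccc(O[Si](C)(C)C(C)(C)C)c(OC)c4)c(O[Si](C)(C)C(C)(C)C)c(OC)c1 | intermediate
18 | (1S,2S)-1-G-2-Q-propane-1,3-diol | COC(=O)CCc1cc([C@@H](CO)[C@H](O)c2ccc(O[Si](C)(C)C(C)(C)C)c(OC)c2)c(O[Si](C)(C)C(C)(C)C)c(OC)c1 | intermediate
19 | methyl 3-(Ar-anti)propanoate | COC(=O)CCc1cc([C@@H](CO[Si](C)(C)C(C)(C)C)[C@H](O[Si](C)(C)C(C)(C)C)c2ccc(O[Si](C)(C)C(C)(C)C)c(OC)c2)c(O[Si](C)(C)C(C)(C)C)c(OC)c1 | intermediate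
20 | 3-(Ar-anti)propanoic acid | OC(=O)CCc1cc([C@@H](CO[Si](C)(C)C(C)(C)C)[C@H](O[Si](C)(C)C(C)(C)C)c2ccc(O[Si](C)(C)C(C)(C)C)c(OC)c2)c(O[Si](C)(C)C(C)(C)C)c(OC)c1 | intermediate
21 | (R)-4-benzyl-1,3-oxazolidin-2-one | O=C1N[C@H](Cc2ccccc2)CO1 | starting material
22 | 3-(Ar-anti)propanoic pivalic anhydride | CC(C)(C)C(=O)OC(=O)CCc1cc([C@@H](CO[Si](C)(C)C(C)(C)C)[C@H](O[Si](C)(C)C(C)(C)C)c2ccc(O[Si](C)(C)C(C)(C)C)c(OC)c2)c(O[Si](C)(C)C(C)(C)C)c(OC)c1 | intermediate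
23 | (4R)-4-benzyl-3-[3-(Ar-anti)propanoyl]-1,3-oxazolidin-2-one | O=C(CCc1cc([C@@H](CO[Si](C)(C)C(C)(C)C)[C@H](O[Si](C)(C)C(C)(C)C)c2ccc(O[Si](C)(C)C(C)(C)C)c(OC)c2)c(O[Si](C)(C)C(C)(C)C)c(OC)c1)N3[C@H](Cc4ccccc4)COC3=O | intermediate
24 | methyl (3S)-4-[(4R)-4-benzyl-2-oxo-1,3-oxazolidin-3-yl]-2-(Ar-syn-methyl)-3-(Ar-anti-methyl)-4-oxobutanoate (C‑2 epimers) | COC(=O)C(Cc1cc([C@H](CO[Si](C)(C)C(C)(C)C)[C@H](O[Si](C)(C)C(C)(C)C)c2ccc(O[Si](C)(C)C(C)(C)C)c(OC)c2)c(O[Si](C)(C)C(C)(C)C)c(OC)c1)[C@H](Cc3cc([C@@H](CO[Si](C)(C)C(C)(C)C)[C@H](O[Si](C)(C)C(C)(C)C)c4ccc(O[Si](C)(C)C(C)(C)C)c(OC)c4)c(O[Si](C)(C)C(C)(C)C)c(OC)c3)C(=O)N5[C@H](Cc6ccccc6)COC5=O | intermediate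
25 | methyl (3S)-2-(Ar-syn-methyl)-3-(Ar-anti-methyl)-4-hydroxybutanoate (C‑2 epimers) | COC(=O)C(Cc1cc([C@H](CO[Si](C)(C)C(C)(C)C)[C@H](O[Si](C)(C)C(C)(C)C)c2ccc(O[Si](C)(C)C(C)(C)C)c(OC)c2)c(O[Si](C)(C)C(C)(C)C)c(OC)c1)[C@H](Cc3cc([C@@H](CO[Si](C)(C)C(C)(C)C)[C@H](O[Si](C)(C)C(C)(C)C)c4ccc(O[Si](C)(C)C(C)(C)C)c(OC)c4)c(O[Si](C)(C)C(C)(C)C)c(OC)c3)CO | intermediate
26 | (3S,4S)-3-(Ar-syn-methyl)-4-(Ar-anti-methyl)dihydrofuran-2(3H)-one (octa‑TBS target) | COc1cc([C@@H](O[Si](C)(C)C(C)(C)C)[C@H](CO[Si](C)(C)C(C)(C)C)c2cc(C[C@@H]3COC(=O)[C@H]3Cc3cc(OC)c(O[Si](C)(C)C(C)(C)C)c([C@H](CO[Si](C)(C)C(C)(C)C)[C@H](O[Si](C)(C)C(C)(C)C)c4ccc(O[Si](C)(C)C(C)(C)C)c(OC)c4)c3)cc(OC)c2O[Si](C)(C)C(C)(C)C)ccc1O[Si](C)(C)C(C)(C)C | intermediate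
27 | CNP0113972.1, (3S,4S)-3-{4-hydroxy-3-[(1S,2R)-1,3-dihydroxy-1-(4-hydroxy-3-methoxyphenyl)propan-2-yl]-5-methoxybenzyl}-4-{4-hydroxy-3-[(1S,2S)-1,3-dihydroxy-1-(4-hydroxy-3-methoxyphenyl)propan-2-yl]-5-methoxybenzyl}dihydrofuran-2(3H)-one | COc1cc([C@@H](O)[C@H](CO)c2cc(C[C@@H]3COC(=O)[C@H]3Cc3cc(OC)c(O)c([C@H](CO)[C@H](O)c4ccc(O)c(OC)c4)c3)cc(OC)c2O)ccc1O | target

## Step count and risks

Total steps: 17. Longest linear sequence: 13 (steps 1–5, 10–14, 15–17).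

**Steps most likely to fail**

1. **Step 15 (oxidative enolate heterocoupling).** Risks are statistical homodimers, slow coupling of two bulky enolates and eroded face selectivity. The fallback sets out from 15 (used together with 23) and comes back at 24. It forms the C8–C8′ bond by polar alkylation instead of one‑electron coupling. Ester 15 is α‑brominated (LDA, THF, −78 °C; then CBr4) to methyl 2-bromo-3-(Ar-syn)propanoate F1 (both C‑2 epimers). The sodium enolate of imide 23 (NaHMDS, THF, −78 → −20 °C) then displaces bromide from F1. Evans face control fixes the imide α‑carbon as S as before, and the ester α‑carbon is again left to the DBU equilibration, so the product is 24.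

2. **Step 10 (Mg‑catalysed anti‑aldol of the arylacetyl imide).** Risks are retro‑aldol or C‑2 epimerisation of the α‑aryl adduct, or an unexpected facial sense. The fallback sets out from 7 and comes back at 19. It sets the anti arm by a syn‑aldol with the enantiomeric auxiliary followed by inversion of the carbinol centre through a ketone:
   - 7 is activated as 9 (PivCl, Et3N) and coupled with 21 (LiCl) to give (4R)-4-benzyl-3-(Q-acetyl)-1,3-oxazolidin-2-one F2.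
   - Bu2BOTf/i‑Pr2NEt aldol with 12 gives (4R)-4-benzyl-3-[(2R,3R)-3-hydroxy-2-Q-3-G-propanoyl]-1,3-oxazolidin-2-one F3.
   - LiBH4 gives (1R,2S)-1-G-2-Q-propane-1,3-diol F4.
   - TBSCl/imidazole at 0 °C silylates only the primary hydroxyl, giving (1R,2S)-3-(TBSO)-1-G-2-Q-propan-1-ol F5.
   - Dess–Martin periodinane (NaHCO3, CH2Cl2) gives (2S)-3-(TBSO)-1-G-2-Q-propan-1-one F6, used at once to avoid α‑epimerisation.
   - Me‑CBS/BH3·SMe2 reduction (catalyst antipode chosen for the 1S configuration; reagent control, aryl as the large group) gives (1S,2S)-3-(TBSO)-1-G-2-Q-propan-1-ol F7.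
   - TBSOTf/2,6‑lutidine converts F7 into 19.

3. **Step 17 (eight‑fold desilylation to a base‑ and acid‑sensitive octol).** Risks are incomplete cleavage of the hindered benzylic silyl ethers, and quinone‑methide or phenylcoumaran chemistry once the phenols are free. The fallback sets out from 26 and comes back at 27. It replaces the single global treatment by an orthogonal two‑stage unmasking. HF·pyridine/pyridine in THF (0 °C → rt) removes only the four alkyl silyl ethers while the phenols stay capped, so neither cyclisation nor quinone‑methide formation is possible; this gives (3S,4S)-lactone tetraol with four aryl TBS ethers F8. A brief TBAF/AcOH treatment at 0 °C then frees the phenols to give 27.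

## Further compounds

F1 | step 15 | methyl 2-bromo-3-(Ar-syn)propanoate (C‑2 epimers) | COC(=O)C(Br)Cc1cc([C@H](CO[Si](C)(C)C(C)(C)C)[C@H](O[Si](C)(C)C(C)(C)C)c2ccc(O[Si](C)(C)C(C)(C)C)c(OC)c2)c(O[Si](C)(C)C(C)(C)C)c(OC)c1
F2 | step 10 | (4R)-4-benzyl-3-(Q-acetyl)-1,3-oxazolidin-2-one | COC(=O)CCc1cc(CC(=O)N2[C@H](Cc3ccccc3)COC2=O)c(O[Si](C)(C)C(C)(C)C)c(OC)c1
F3 | step 10 | (4R)-4-benzyl-3-[(2R,3R)-3-hydroxy-2-Q-3-G-propanoyl]-1,3-oxazolidin-2-one | COC(=O)CCc1cc([C@@H](C(=O)N2[C@H](Cc3ccccc3)COC2=O)[C@@H](O)c4ccc(O[Si](C)(C)C(C)(C)C)c(OC)c4)c(O[Si](C)(C)C(C)(C)C)c(OC)c1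
F4 | step 10 | (1R,2S)-1-G-2-Q-propane-1,3-diol | COC(=O)CCc1cc([C@@H](CO)[C@@H](O)c2ccc(O[Si](C)(C)C(C)(C)C)c(OC)c2)c(O[Si](C)(C)C(C)(C)C)c(OC)c1
F5 | step 10 | (1R,2S)-3-(TBSO)-1-G-2-Q-propan-1-ol | COC(=O)CCc1cc([C@@H](CO[Si](C)(C)C(C)(C)C)[C@@H](O)c2ccc(O[Si](C)(C)C(C)(C)C)c(OC)c2)c(O[Si](C)(C)C(C)(C)C)c(OC)c1
F6 | step 10 | (2S)-3-(TBSO)-1-G-2-Q-propan-1-one | COC(=O)CCc1cc([C@@H](CO[Si](C)(C)C(C)(C)C)C(=O)c2ccc(O[Si](C)(C)C(C)(C)C)c(OC)c2)c(O[Si](C)(C)C(C)(C)C)c(OC)c1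
F7 | step 10 | (1S,2S)-3-(TBSO)-1-G-2-Q-propan-1-ol | COC(=O)CCc1cc([C@@H](CO[Si](C)(C)C(C)(C)C)[C@H](O)c2ccc(O[Si](C)(C)C(C)(C)C)c(OC)c2)c(O[Si](C)(C)C(C)(C)C)c(OC)c1
F8 | step 17 | (3S,4S)-lactone tetraol with four aryl TBS ethers | COc1cc([C@@H](O)[C@H](CO)c2cc(C[C@@H]3COC(=O)[C@H]3Cc3cc(OC)c(O[Si](C)(C)C(C)(C)C)c([C@H](CO)[C@H](O)c4ccc(O[Si](C)(C)C(C)(C)C)c(OC)c4)c3)cc(OC)c2O[Si](C)(C)C(C)(C)C)ccc1O[Si](C)(C)C(C)(C)C
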